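**Retrosynthetic overview**

1. The strategy rests on the 1,3-relationship, across C1', between the C2' carbinol oxygen of the side chain and the oxygen-bearing C2 of the chromone. This is the pattern of a 2-substituted 2,3-dihydro-4-pyranone whose ring oxygen is the carbinol oxygen rather than the phenol oxygen.
2. Target 12 is therefore traced back to dihydropyranone 9 by an acid-mediated ring switch: the vinylogous ester is hydrolysed and a freed phenol recloses on the other carbonyl. The chromone pyranone ring is formed last and the benzene ring is bought.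
3. Dihydropyranone 9 is disconnected by a titanium–BINOL hetero-Diels–Alder (Mukaiyama aldol, then cyclodehydration) into aryl bis(silyloxy)diene 6 and methyl 6-oxohexanoate 7. This forms C1'–C2' and the bond from the C2' oxygen to the future C4, and sets C2'.
4. Diene 6 comes from aryl 1,3-diketone 4 by two-stage silylation; 4 comes from bis-MOM acetophenone 2 and ethyl acetate by Claisen condensation; 2 comes from commercial 2',6'-dihydroxy-4'-methoxyacetophenone 1.

Key step: step 5

Remark on locants: chromone atoms are C2–C8a; the side chain is C1' (CH2 on C2) and C2' (carbinol, R configuration).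

Assumption: the (S)-BINOL–titanium catalyst is taken to deliver the nucleophile to the Si face of the unbranched aldehyde, the usual sense for this catalyst family, which corresponds to (R) at C2'. The sense is to be confirmed on 9, and the antipodal ligand used if it proves opposite.

**Route**

Step 1
Reactants: 1 1-(2,6-dihydroxy-4-methoxyphenyl)ethan-1-one
Product: 2 1-[2,6-bis(methoxymethoxy)-4-methoxyphenyl]ethan-1-one
Conditions: NaH (2.2 equiv), MOMCl (2.5 equiv), DMF, 0 °C to rt
Reagents that add atoms: chloromethyl methyl ether (MOMCl), COCCl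
Why: Williamson-type O-alkylation in which NaH turns both phenols, including the carbonyl-chelated one, into phenoxides that displace chloride from MOMCl, giving acetal ethers that survive all basic steps and fall to the acid that later triggers the ring switch.

Step 2
Reactants: 2 1-[2,6-bis(methoxymethoxy)-4-methoxyphenyl]ethan-1-one; 3 ethyl acetate
Product: 4 1-[2,6-bis(methoxymethoxy)-4-methoxyphenyl]butane-1,3-dione
Conditions: NaH (2.5 equiv), EtOAc (5 equiv), THF, reflux; then AcOH quench, 0 °C
Reagents that add atoms: none
Why: Crossed Claisen condensation in which the methyl ketone is enolised and acetylated by ethyl acetate, driven by irreversible deprotonation of the 1,3-diketone formed, with the aryl MOM ethers untouched by base and by the weak-acid quench.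

Step 3
Reactants: 4 1-[2,6-bis(methoxymethoxy)-4-methoxyphenyl]butane-1,3-dione
Product: 5 (Z)-1-[2,6-bis(methoxymethoxy)-4-methoxyphenyl]-3-(trimethylsilyloxy)but-2-en-1-one
Conditions: Me3SiCl (1.5 equiv), Et3N (1.6 equiv), toluene, rt; filtration under argon
Reagents that add atoms: chlorotrimethylsilane, C[Si](C)(C)Cl
Why: Soft enolisation and O-silylation of the enolised diketone gives the mono silyl enol ether without a Lewis-acidic silyl triflate, which would endanger the aryl MOM ethers; the silyl group may shuttle between the two oxygens and either form converges in step 4.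

Step 4
Reactants: 5 (Z)-1-[2,6-bis(methoxymethoxy)-4-methoxyphenyl]-3-(trimethylsilyloxy)but-2-en-1-one
Product: 6 (Z)-1-[2,6-bis(methoxymethoxy)-4-methoxyphenyl]-1,3-bis(trimethylsilyloxy)buta-1,3-diene
Conditions: LDA (1.2 equiv), THF, −78 °C; Me3SiCl (1.3 equiv), −78 °C to rt; pentane, filtration under argon, used crude
Reagents that add atoms: chlorotrimethylsilane, C[Si](C)(C)Cl
Why: Low-temperature deprotonation at the methyl terminus followed by O-silylation is the standard two-stage preparation of 1,3-bis(silyloxy)buta-1,3-dienes from 1,3-diketones; the moisture-sensitive diene is used at once, and its enol ether geometry is immaterial because it is lost in step 5.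

Step 5
Reactants: 6 (Z)-1-[2,6-bis(methoxymethoxy)-4-methoxyphenyl]-1,3-bis(trimethylsilyloxy)buta-1,3-diene; 7 methyl 6-oxohexanoate
Product: 9 methyl 5-[(2R)-6-[2,6-bis(methoxymethoxy)-4-methoxyphenyl]-4-oxo-3,4-dihydro-2H-pyran-2-yl]pentanoate, via aldol adduct 8 (not isolated)
Conditions: (S)-BINOL (20 mol%), Ti(OiPr)4 (20 mol%), 4 Å MS, THF, −78 °C to rt; then TFA, CH2Cl2, 0 °C
Reagents that add atoms: none
Why: The titanium–BINOL complex (tetravalent titanium) binds the aldehyde of 7 and the terminal CH2 of diene 6 adds to its Si face in a vinylogous Mukaiyama aldol that forms C1'–C2'; TFA then strips the silyl groups to give adduct 8 and drives addition of the C2' oxygen to the aryl ketone carbon with loss of water, so the net change is a hetero-Diels–Alder [4+2]. The closest known reaction type is the titanium–BINOL-catalysed formal hetero-Diels–Alder of 1-alkoxy-3-silyloxy dienes, and of diketone-derived bis(silyloxy) dienes, with aldehydes to give 2-substituted 2,3-dihydro-4-pyranones. The dihydropyranone ring closes by 6-exo-trig attack of the carbinol oxygen on the aryl C=O followed by dehydration to the vinylogous ester, closure on the other carbonyl being excluded because it would need a four-membered ring. The single new stereocentre C2' is controlled by the BINOL enantiomer on titanium, (S)-BINOL being chosen for Si-face delivery, which is (R) here. The step needs enantioface selectivity (ligand), terminal rather than internal attack of the diene (the vinylogous CH2 of a 1,3-bis(silyloxy) diene is its most nucleophilic and least hindered carbon) and aldehyde-over-ester chemoselectivity (the methyl ester is inert to this mild Lewis acid). Partial loss of MOM groups to TFA would be harmless, since step 6 removes them.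

Step 6
Reactants: 9 methyl 5-[(2R)-6-[2,6-bis(methoxymethoxy)-4-methoxyphenyl]-4-oxo-3,4-dihydro-2H-pyran-2-yl]pentanoate
Product: 12 methyl (R)-6-hydroxy-7-(5-hydroxy-7-methoxy-4-oxo-4H-chromen-2-yl)heptanoate (penithochromone O), via bis-phenol dihydropyranone 10 (not isolated), via open-chain hydroxy diketone 11 (not isolated)
Conditions: HCl (2 M) in MeOH/H2O 9:1, 50 °C
Reagents that add atoms: water, O
Why: Acid-catalysed acetal cleavage frees both phenols (10), conjugate addition of water at the aryl-bearing carbon opens the vinylogous ester to hydroxy diketone 11 without touching the C2'–O bond, and a phenol then condenses with the other carbonyl (cyclodehydration as in the closing stage of a Baker–Venkataraman chromone synthesis) to give the aromatic, hydrogen-bonded 5-hydroxychromone as the thermodynamic sink, while methanol as bulk solvent keeps the methyl ester intact.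

**Compound list**

1 | 1-(2,6-dihydroxy-4-methoxyphenyl)ethan-1-one | CC(=O)c1c(O)cc(OC)cc1O | starting material
2 | 1-[2,6-bis(methoxymethoxy)-4-methoxyphenyl]ethan-1-one | CC(=O)c1c(OCOC)cc(OC)cc1OCOC | intermediate
3 | ethyl acetate | CCOC(C)=O | starting material
4 | 1-[2,6-bis(methoxymethoxy)-4-methoxyphenyl]butane-1,3-dione | CC(=O)CC(=O)c1c(OCOC)cc(OC)cc1OCOC | intermediate
5 | (Z)-1-[2,6-bis(methoxymethoxy)-4-methoxyphenyl]-3-(trimethylsilyloxy)but-2-en-1-one | C/C(O[Si](C)(C)C)=C/C(=O)c1c(OCOC)cc(OC)cc1OCOC | intermediate
6 | (Z)-1-[2,6-bis(methoxymethoxy)-4-methoxyphenyl]-1,3-bis(trimethylsilyloxy)buta-1,3-diene | C=C(O[Si](C)(C)C)/C=C(\O[Si](C)(C)C)c1c(OCOC)cc(OC)cc1OCOC | intermediate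
7 | methyl 6-oxohexanoate | COC(=O)CCCCC=O | starting material
8 | methyl (R)-10-[2,6-bis(methoxymethoxy)-4-methoxyphenyl]-6-hydroxy-8,10-dioxodecanoate | COC(=O)CCCC[C@@H](O)CC(=O)CC(=O)c1c(OCOC)cc(OC)cc1OCOC | intermediate
9 | methyl 5-[(2R)-6-[2,6-bis(methoxymethoxy)-4-methoxyphenyl]-4-oxo-3,4-dihydro-2H-pyran-2-yl]pentanoate | COC(=O)CCCC[C@@H]1CC(=O)C=C(O1)c1c(OCOC)cc(OC)cc1OCOC | intermediate
10 | methyl 5-[(2R)-6-(2,6-dihydroxy-4-methoxyphenyl)-4-oxo-3,4-dihydro-2H-pyran-2-yl]pentanoate | COC(=O)CCCC[C@@H]1CC(=O)C=C(O1)c1c(O)cc(OC)cc1O | intermediate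
11 | methyl (R)-10-(2,6-dihydroxy-4-methoxyphenyl)-6-hydroxy-8,10-dioxodecanoate | COC(=O)CCCC[C@@H](O)CC(=O)CC(=O)c1c(O)cc(OC)cc1O | intermediate
12 | methyl (R)-6-hydroxy-7-(5-hydroxy-7-methoxy-4-oxo-4H-chromen-2-yl)heptanoate (penithochromone O) | COC(=O)CCCC[C@@H](O)Cc1cc(=O)c2c(O)cc(OC)cc2o1 | target

**Step count**

Total steps: 6. Longest linear sequence: 6 (1 → 2 → 4 → 5 → 6 → 9 → 12).

**Steps most likely to fail**

Step 5. The hindered, Lewis-basic diene and the unbranched aldehyde may give poor facial selectivity or slow turnover of the titanium catalyst. The fallback moves stereocontrol to a stoichiometric chiral reagent and assembles the diketone afterwards. It sets out from aldehyde 7. Brown allylboration with (−)-B-allyldiisopinocampheylborane (the reagent from (+)-α-pinene, expected to add to the Si face; Et2O, −78 °C; NaBO3·4H2O work-up) should give methyl (R)-6-hydroxynon-8-enoate F1. Silylation (TBSCl, imidazole, DMF) gives methyl (R)-6-(tert-butyldimethylsilyloxy)non-8-enoate F2. Ozonolysis (O3, CH2Cl2, −78 °C; PPh3) gives methyl (R)-6-(tert-butyldimethylsilyloxy)-8-oxooctanoate F3. Aldol addition of ketone 2, deprotonated with LDA (THF, −78 °C), gives methyl (6R)-10-[2,6-bis(methoxymethoxy)-4-methoxyphenyl]-6-(tert-butyldimethylsilyloxy)-8-hydroxy-10-oxodecanoate F4, whose C8 epimers are of no consequence. Dess–Martin oxidation (NaHCO3, CH2Cl2) gives methyl (R)-10-[2,6-bis(methoxymethoxy)-4-methoxyphenyl]-6-(tert-butyldimethylsilyloxy)-8,10-dioxodecanoate F5. Exposure of F5 to the conditions of step 6 should remove the silyl and MOM groups and cyclise, so the fallback comes back to the route at 12.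

Step 6. Opening of the hindered vinylogous ester may be slow. Competing processes are acid-promoted elimination across C1'–C2', retro-oxa-Michael erosion of the C2' configuration, and ester hydrolysis. The fallback closes the chromone from an open-chain diketone whose carbinol is masked, so that no vinylogous ester has to be hydrolysed. It sets out from aldol adduct 8, obtained by replacing the TFA treatment of step 5 with a buffered fluoride work-up (KF, MeOH, pH 7 buffer, 0 °C). Silylation (TBDPSCl, imidazole, DMF) gives methyl (R)-10-[2,6-bis(methoxymethoxy)-4-methoxyphenyl]-6-(tert-butyldiphenylsilyloxy)-8,10-dioxodecanoate F6. HCl in MeOH (rt to 40 °C) removes the MOM groups and cyclodehydrates the o-hydroxyaryl diketone to methyl (R)-6-(tert-butyldiphenylsilyloxy)-7-(5-hydroxy-7-methoxy-4-oxo-4H-chromen-2-yl)heptanoate F7. HF·pyridine (THF, 0 °C to rt) then frees the carbinol, and the fallback comes back to the route at 12.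

Step 4. The second enolisation may be incomplete, or the bis(trimethylsilyl) diene may lose silyl groups by adventitious hydrolysis before it reaches the catalyst. The fallback uses a sturdier diene made by a different enolisation mode. It sets out from diketone 4, which is doubly deprotonated (LDA, 2.3 equiv, THF, −78 to 0 °C) and trapped with Et3SiCl to give (Z)-1-[2,6-bis(methoxymethoxy)-4-methoxyphenyl]-1,3-bis(triethylsilyloxy)buta-1,3-diene F8. This diene tolerates salt removal and storage. It is carried through the conditions of step 5 with aldehyde 7, with a longer TFA treatment for desilylation, and comes back to the route at 9.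

**Further compounds**

F1 | step 5 | methyl (R)-6-hydroxynon-8-enoate | COC(=O)CCCC[C@@H](O)CC=C
F2 | step 5 | methyl (R)-6-(tert-butyldimethylsilyloxy)non-8-enoate | COC(=O)CCCC[C@@H](O[Si](C)(C)C(C)(C)C)CC=C
F3 | step 5 | methyl (R)-6-(tert-butyldimethylsilyloxy)-8-oxooctanoate | COC(=O)CCCC[C@@H](O[Si](C)(C)C(C)(C)C)CC=O
F4 | step 5 | methyl (6R)-10-[2,6-bis(methoxymethoxy)-4-methoxyphenyl]-6-(tert-butyldimethylsilyloxy)-8-hydroxy-10-oxodecanoate (both C8 epimers) | COC(=O)CCCC[C@@H](O[Si](C)(C)C(C)(C)C)CC(O)CC(=O)c1c(OCOC)cc(OC)cc1OCOC
F5 | step 5 | methyl (R)-10-[2,6-bis(methoxymethoxy)-4-methoxyphenyl]-6-(tert-butyldimethylsilyloxy)-8,10-dioxodecanoate | COC(=O)CCCC[C@@H](O[Si](C)(C)C(C)(C)C)CC(=O)CC(=O)c1c(OCOC)cc(OC)cc1OCOC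
F6 | step 6 | methyl (R)-10-[2,6-bis(methoxymethoxy)-4-methoxyphenyl]-6-(tert-butyldiphenylsilyloxy)-8,10-dioxodecanoate | COC(=O)CCCC[C@@H](O[Si](c1ccccc1)(c1ccccc1)C(C)(C)C)CC(=O)CC(=O)c1c(OCOC)cc(OC)cc1OCOC
F7 | step 6 | methyl (R)-6-(tert-butyldiphenylsilyloxy)-7-(5-hydroxy-7-methoxy-4-oxo-4H-chromen-2-yl)heptanoate | COC(=O)CCCC[C@@H](O[Si](c1ccccc1)(c1ccccc1)C(C)(C)C)Cc1cc(=O)c2c(O)cc(OC)cc2o1
F8 | step 4 | (Z)-1-[2,6-bis(methoxymethoxy)-4-methoxyphenyl]-1,3-bis(triethylsilyloxy)buta-1,3-diene | C=C(O[Si](CC)(CC)CC)/C=C(\O[Si](CC)(CC)CC)c1c(OCOC)cc(OC)cc1OCOC
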